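In a one-step world, one reagent meets one starting material, and 1.20 equiv is an excess.

    starting material + reagent → first product (k1 = 4.6 L mol⁻¹ s⁻¹)
    reagent + double product → tris adduct (k2 = 5.5 L mol⁻¹ s⁻¹)
    starting material ⇌ dormant form (K3 = 4.4, k3 = 0.25 s⁻¹)
    reagent + first product → double product (k4 = 2.8 L mol⁻¹ s⁻¹)

starting material 13 mM; reagent 1.20 equiv; time 20 min

- at 20 min, what has stopped the reaction, if anything has (it is still moving / all of the starting material has reacted / the reagent has run out first)
- how much tris adduct there is at 20 min, in percent of the starting material charged

- the reaction counts as stopped when no species that holds the starting material changes by six tenths of a point or more over the second half of the time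
- run time (flask): 20 min

**Reagent cover.** This flask differs: the tris adduct holds 3 reagents per starting material, one each from steps 1, 4 and 2. The charge therefore folds into one number, the cover, meaning equivalents charged over equivalents the full chain demands: 0.400. The cover stands below 1, so reagent is the limiting reagent here, and tris adduct has a ceiling of 40.0%.

**Enough time?** The cover knows no clock. Starting material and dormant form relax in 2.26 s, faster than step 1 consumes starting material, so a free share of 0.185 stands in the pool. Replacing the falling reagent by its mean, half the charge, gives the pool a half-life near 1.74 min, much shorter than the run. This reckoning therefore expects the reagent to stop this flask before 20 min, with tris adduct under the ceiling wherever first product or double product remain, each holding reagent too. It gives no closer figure.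

**Forecast.** The forecast says the reagent has run out first, with 29% tris adduct, “with each molecule consuming up to three reagents”.

**Result.** In the simulation of this flask, the reagent has run out first, with 0% of the reagent left at 20.0 min, and tris adduct stands at 28.7%, below the 40.0% that the cover allows. The neighbouring flask, charged with 3.00 equiv of reagent, has a cover of 1.00, so its ceiling is the whole charge of starting material. That flask reaches 96.8% tris adduct, with 2.6% of its reagent left and 0.35% of its starting material.

The numbers of this flask were drawn at random within sensible limits.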